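The oxolan-3-one ring (O15, C1, C14, C13, C12 of the 15-oxabicyclo[10.2.1]pentadecane core) is read as the adduct of a cyclic carbonyl ylide (C1–O15–C12) with a ketene equivalent (C14–C13). An oxidopyrylium [5+2] cycloaddition of a flat, maltol-derived pyrylium salt with enantiopure p-tolyl vinyl sulfoxide forms the C1–C14 and C12–C13 bonds in one operation. It closes the oxolane, forces its two future side arms cis (they are the ends of a three-carbon bridge) and sets the absolute configuration. The bridge is then cut to a formyl and a carboxymethyl arm, which are joined to a carvone-derived chain and closed to the 14-membered ring by metathesis.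

Key step: step 3

Assumption: the (R)-sulfinyl group is taken to steer the dipolarophile to the ylide face that gives the (1S,5S) adduct 6, as in the related oxidopyridinium cycloadditions of this sulfoxide; if the other face is preferred, the enantiomeric sulfoxide (from the equally available (1S,2R,5S)-menthyl (R)-sulfinate) is used.

Step 1
Reactants: 1 (1R,2S,5R)-5-methyl-2-(propan-2-yl)cyclohexyl (S)-4-methylbenzenesulfinate
Product: 2 (R)-1-(ethenesulfinyl)-4-methylbenzene
Conditions: CH2=CHMgBr, THF/toluene, −78 °C to 0 °C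
Reagents that add atoms: vinylmagnesium bromide, C=C[Mg]Br
Why: Andersen sulfoxide synthesis, in which the Grignard reagent displaces menthoxide at sulfur with inversion, so that the (S)-sulfinate should give the (R)-sulfoxide as one enantiomer.

Step 2
Reactants: 3 maltol (3-hydroxy-2-methyl-4H-pyran-4-one)
Product: 4 3-hydroxy-4-methoxy-2-methylpyrylium trifluoromethanesulfonate
Conditions: MeOTf, CH2Cl2, 40 °C
Reagents that add atoms: methyl trifluoromethanesulfonate, COS(=O)(=O)C(F)(F)F
Why: O-methylation of the vinylogous-ester carbonyl oxygen of the 4-pyranone by a hard alkylating agent (pyrylium salt formation) should give the aromatic salt that stores the ylide; no stereocentre is formed.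

Step 3
Reactants: 4 3-hydroxy-4-methoxy-2-methylpyrylium trifluoromethanesulfonate; 2 (R)-1-(ethenesulfinyl)-4-methylbenzene
Product: 6 (1S,5S,6R)-3-methoxy-1-methyl-6-[(R)-4-methylbenzenesulfinyl]-8-oxabicyclo[3.2.1]oct-3-en-2-one, via oxidopyrylium ylide 5 (not isolated)
Conditions: iPr2NEt (slow addition), 2 (3 equiv), CHCl3, 40 °C; diastereomers separated by chromatography
Reagents that add atoms: none
Why: The amine removes the hydroxyl proton of 4 to give the 4-methoxy-3-oxidopyrylium ylide 5, a cyclic carbonyl ylide, which adds across its C2 and C6 termini to the vinyl sulfoxide in a concerted, asynchronous [5+2] (4π + 2π) cycloaddition that forms both C–C bonds at once. The closest known reaction type is the oxidopyrylium–alkene [5+2] cycloaddition of ylides from 3-hydroxy-4-pyranones with electron-poor alkenes, and the use of this sulfoxide as a chiral dipolarophile follows its cycloadditions with oxidopyridinium betaines. The oxolane ring (O8, C1, C7, C6, C5) and the seven-membered enone ring close together by suprafacial addition on both partners, so the two bridgehead bonds that later become the side arms are cis by necessity. Both bridgehead stereocentres (C1, C5) arise from the choice of ylide face, which is controlled by the sulfur stereocentre, while the exo or endo position of sulfur at C6 does not matter because C6 becomes the ketone carbon. Regioselectivity is needed (CH2 to the methyl-bearing terminus) and is secured electronically, since the unsubstituted alkene carbon pairs with the oxido-substituted ylide terminus as for acrylates and acrylonitrile, and sterically, since the smaller alkene terminus meets the substituted ylide terminus. Selectivity over dimerisation of the ylide is secured by excess dipolarophile and slow generation of the ylide.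

Step 4
Reactants: 6 (1S,5S,6R)-3-methoxy-1-methyl-6-[(R)-4-methylbenzenesulfinyl]-8-oxabicyclo[3.2.1]oct-3-en-2-one
Product: 7 (1S,5S,6R)-3-methoxy-1-methyl-6-[(R)-4-methylbenzenesulfinyl]-8-oxabicyclo[3.2.1]oct-3-en-2-ol (either C2 epimer)
Conditions: NaBH4, CeCl3·7H2O, MeOH, −78 °C to −40 °C
Reagents that add atoms: none
Why: Luche 1,2-reduction of the α-methoxy enone should leave the enol ether and the sulfoxide untouched, and the configuration of the new carbinol carbon is immaterial because this carbon becomes a formyl group.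

Step 5
Reactants: 7 (1S,5S,6R)-3-methoxy-1-methyl-6-[(R)-4-methylbenzenesulfinyl]-8-oxabicyclo[3.2.1]oct-3-en-2-ol
Product: 9 2-[(2S,3R,5S)-5-formyl-5-methyl-3-[(R)-4-methylbenzenesulfinyl]oxolan-2-yl]acetic acid, via acyloin 8 (not isolated)
Conditions: H5IO6, THF/H2O, 0 °C to rt
Reagents that add atoms: water, O
Why: Aqueous periodic acid should hydrolyse the methyl enol ether to acyloin 8 and then cleave its C2–C3 bond (Malaprade cleavage), turning the bridge into a formyl group on the methyl-bearing carbon and a carboxymethyl arm on the other; no stereocentre is touched, so the arms stay cis.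

Step 6
Reactants: 9 2-[(2S,3R,5S)-5-formyl-5-methyl-3-[(R)-4-methylbenzenesulfinyl]oxolan-2-yl]acetic acid
Product: 10 2-[(2S,3R,5S)-5-ethenyl-5-methyl-3-[(R)-4-methylbenzenesulfinyl]oxolan-2-yl]acetic acid
Conditions: Ph3PCH3Br, KHMDS (ylide, 2.5 equiv), THF, −78 °C to rt; acidic work-up
Reagents that add atoms: methyltriphenylphosphonium bromide, C[P+](c1ccccc1)(c1ccccc1)c1ccccc1.[Br-]
Why: Wittig methylenation of the non-enolisable α-alkoxy aldehyde, in which the carboxylate and the sulfoxide are inert to the ylide and no stereocentre is affected.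

Step 7
Reactants: 10 2-[(2S,3R,5S)-5-ethenyl-5-methyl-3-[(R)-4-methylbenzenesulfinyl]oxolan-2-yl]acetic acid
Product: 11 S-pyridin-2-yl 2-[(2S,3R,5S)-5-ethenyl-5-methyl-3-[(R)-4-methylbenzenesulfinyl]oxolan-2-yl]ethanethioate
Conditions: 2,2′-dipyridyl disulfide, PPh3, CH2Cl2, rt
Reagents that add atoms: 2,2′-dipyridyl disulfide, c1ccc(SSc2ccccn2)nc1
Why: Mukaiyama redox condensation (disulfide/phosphine) should give the 2-pyridyl thioester, the acyl partner of the later ketone synthesis, under neutral conditions that leave all stereocentres alone.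

Step 8
Reactants: 12 (R)-carvone
Product: 13 (1R,4R,6R)-1-methyl-4-(prop-1-en-2-yl)-7-oxabicyclo[4.1.0]heptan-2-one
Conditions: 30% aq. H2O2, NaOH (cat.), MeOH, 0 °C
Reagents that add atoms: hydrogen peroxide, OO
Why: Weitz–Scheffer nucleophilic epoxidation attacks only the electron-poor enone double bond and spares the isopropenyl group; the oxirane should form anti to the isopropenyl group, and both new centres are removed in the next step.

Step 9
Reactants: 13 (1R,4R,6R)-1-methyl-4-(prop-1-en-2-yl)-7-oxabicyclo[4.1.0]heptan-2-one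
Product: 16 (3R)-5-oxo-3-(prop-1-en-2-yl)pentanoic acid, via diol 14 (not isolated), via dioxo aldehyde 15 (not isolated)
Conditions: H5IO6 (2.2 equiv), THF/H2O, 0 °C to rt
Reagents that add atoms: water, O
Why: Acid opening of the oxirane to diol 14 followed by two Malaprade cleavages (the glycol, then the 1,2-diketone of 15) should excise the methyl-bearing carbon as acetic acid, while the carvone stereocentre is not part of any bond that breaks.

Step 10
Reactants: 17 methyl 2-[bis(2,2,2-trifluoroethoxy)phosphoryl]acetate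
Product: 18 methyl 2-[bis(2,2,2-trifluoroethoxy)phosphoryl]pent-4-enoate (racemic)
Conditions: NaH, THF, 0 °C; allyl bromide, 0 °C to rt
Reagents that add atoms: allyl bromide, C=CCBr
Why: SN2 C-alkylation of the stabilised phosphonoacetate carbanion with a reactive allylic bromide; the new centre is racemic and becomes sp2 in the next step.

Step 11
Reactants: 16 (3R)-5-oxo-3-(prop-1-en-2-yl)pentanoic acid; 18 methyl 2-[bis(2,2,2-trifluoroethoxy)phosphoryl]pent-4-enoate
Product: 19 (3R,5Z)-6-(methoxycarbonyl)-3-(prop-1-en-2-yl)nona-5,8-dienoic acid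
Conditions: 18 (2.2 equiv), KHMDS (2.1 equiv), 18-crown-6, THF, −78 °C; then 16; acidic work-up
Reagents that add atoms: none
Why: Still–Gennari variant of the Horner–Wadsworth–Emmons olefination, in which the trifluoroethyl phosphonate under dissociating conditions should give kinetically the trisubstituted enoate with the ester cis to the aldehyde-derived chain (Z), the geometry required in the ring.

Step 12
Reactants: 19 (3R,5Z)-6-(methoxycarbonyl)-3-(prop-1-en-2-yl)nona-5,8-dienoic acid
Product: 20 1,3-dioxoisoindolin-2-yl (3R,5Z)-6-(methoxycarbonyl)-3-(prop-1-en-2-yl)nona-5,8-dienoate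
Conditions: N-hydroxyphthalimide, DIC, DMAP (cat.), CH2Cl2, rt
Reagents that add atoms: N-hydroxyphthalimide, O=C1c2ccccc2C(=O)N1O
Why: Steglich-type carbodiimide esterification should give the redox-active ester without touching the remote stereocentre or the enoate geometry.

Step 13
Reactants: 11 S-pyridin-2-yl 2-[(2S,3R,5S)-5-ethenyl-5-methyl-3-[(R)-4-methylbenzenesulfinyl]oxolan-2-yl]ethanethioate; 20 1,3-dioxoisoindolin-2-yl (3R,5Z)-6-(methoxycarbonyl)-3-(prop-1-en-2-yl)nona-5,8-dienoate
Product: 21 methyl (2Z,5R)-8-[(2S,3R,5S)-5-ethenyl-5-methyl-3-[(R)-4-methylbenzenesulfinyl]oxolan-2-yl]-7-oxo-2-(prop-2-en-1-yl)-5-(prop-1-en-2-yl)oct-2-enoate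
Conditions: NiBr2(MeOCH2CH2OMe) (cat.), 4,4′-di-tert-butyl-2,2′-bipyridine, Zn, DMA/THF, rt
Reagents that add atoms: none
Why: Nickel-catalysed decarboxylative cross-electrophile coupling, in which reduction of the phthalimide ester releases a primary alkyl radical that the acyl–nickel species from the pyridyl thioester captures to give the dialkyl ketone; no stereocentre is formed and the one next to the radical carbon is not involved.

Step 14
Reactants: 21 methyl (2Z,5R)-8-[(2S,3R,5S)-5-ethenyl-5-methyl-3-[(R)-4-methylbenzenesulfinyl]oxolan-2-yl]-7-oxo-2-(prop-2-en-1-yl)-5-(prop-1-en-2-yl)oct-2-enoate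
Product: 22 methyl (1S,2E,5Z,8R,12S,13R)-1-methyl-13-[(R)-4-methylbenzenesulfinyl]-10-oxo-8-(prop-1-en-2-yl)-15-oxabicyclo[10.2.1]pentadeca-2,5-diene-5-carboxylate
Conditions: second-generation Hoveyda–Grubbs catalyst (10 mol%), CH2Cl2 (1 mM), 40 °C
Reagents that add atoms: none
Why: Ring-closing olefin metathesis between the two monosubstituted alkenes (the isopropenyl group and the trisubstituted enoate react far more slowly) should close the 14-membered carbocycle across the cis arms of the oxolane; the geometry of the new alkene is immaterial because it is oxidised next.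

Step 15
Reactants: 22 methyl (1S,2E,5Z,8R,12S,13R)-1-methyl-13-[(R)-4-methylbenzenesulfinyl]-10-oxo-8-(prop-1-en-2-yl)-15-oxabicyclo[10.2.1]pentadeca-2,5-diene-5-carboxylate
Product: 23 methyl (1R,5Z,8R,12S,13R)-1-methyl-13-[(R)-4-methylbenzenesulfinyl]-3,10-dioxo-8-(prop-1-en-2-yl)-15-oxabicyclo[10.2.1]pentadec-5-ene-5-carboxylate
Conditions: Pd(OAc)2 (cat.), 1,4-benzoquinone, aq. HBF4, DMA/MeCN/H2O, rt
Reagents that add atoms: water, O
Why: Wacker–Tsuji oxidation of the internal alkene, in which the electron-withdrawing allylic ring oxygen and the fully substituted neighbouring carbon should direct water to the distal alkene carbon (C3) and so give the β-alkoxy ketone; no stereocentre is formed.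

Step 16
Reactants: 23 methyl (1R,5Z,8R,12S,13R)-1-methyl-13-[(R)-4-methylbenzenesulfinyl]-3,10-dioxo-8-(prop-1-en-2-yl)-15-oxabicyclo[10.2.1]pentadec-5-ene-5-carboxylate
Product: 25 methyl (1R,5Z,8R,12S)-1-methyl-3,10,13-trioxo-8-(prop-1-en-2-yl)-15-oxabicyclo[10.2.1]pentadec-5-ene-5-carboxylate, via trifluoroacetoxy sulfide 24 (not isolated)
Conditions: (CF3CO)2O, 2,6-lutidine, CH2Cl2, −20 °C; then aq. NaHCO3, 0 °C
Reagents that add atoms: trifluoroacetic anhydride, O=C(OC(=O)C(F)(F)F)C(F)(F)F
Why: Pummerer rearrangement, in which O-acylation of the sulfoxide, loss of the α-proton and return of trifluoroacetate give the S,O-acetal 24 whose mild hydrolysis releases the ketone; the adjacent C12 stereocentre should keep its configuration because the cold, weakly basic conditions do not enolise the new α-alkoxy ketone.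

Compound list
1 | (1R,2S,5R)-5-methyl-2-(propan-2-yl)cyclohexyl (S)-4-methylbenzenesulfinate | C[C@@H]1CC[C@H]([C@@H](C1)O[S@](=O)c2ccc(C)cc2)C(C)C | starting material
2 | (R)-1-(ethenesulfinyl)-4-methylbenzene ((R)-p-tolyl vinyl sulfoxide) | C=C[S@@](=O)c1ccc(C)cc1 | intermediate
3 | maltol (3-hydroxy-2-methyl-4H-pyran-4-one) | CC1=C(O)C(=O)C=CO1 | starting material
4 | 3-hydroxy-4-methoxy-2-methylpyrylium trifluoromethanesulfonate | COc1cc[o+]c(C)c1O.[O-]S(=O)(=O)C(F)(F)F | intermediate
5 | 4-methoxy-2-methylpyrylium-3-olate (oxidopyrylium ylide) | COc1cc[o+]c(C)c1[O-] | intermediate (not isolated)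
6 | (1S,5S,6R)-3-methoxy-1-methyl-6-[(R)-4-methylbenzenesulfinyl]-8-oxabicyclo[3.2.1]oct-3-en-2-one (6-exo isomer drawn; the 6-endo isomer of the same bridgehead configuration serves equally) | O=C1[C@]2(C)C[C@@H]([S@@](=O)c3ccc(C)cc3)[C@H](C=C1OC)O2 | intermediate
7 | (1S,5S,6R)-3-methoxy-1-methyl-6-[(R)-4-methylbenzenesulfinyl]-8-oxabicyclo[3.2.1]oct-3-en-2-ol (C2 configuration not defined) | OC1[C@]2(C)C[C@@H]([S@@](=O)c3ccc(C)cc3)[C@H](C=C1OC)O2 | intermediate
8 | (1S,5S,6R)-2-hydroxy-1-methyl-6-[(R)-4-methylbenzenesulfinyl]-8-oxabicyclo[3.2.1]octan-3-one (acyloin) | OC1[C@]2(C)C[C@@H]([S@@](=O)c3ccc(C)cc3)[C@H](CC1=O)O2 | intermediate (not isolated)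
9 | 2-[(2S,3R,5S)-5-formyl-5-methyl-3-[(R)-4-methylbenzenesulfinyl]oxolan-2-yl]acetic acid | O=C[C@]1(C)C[C@@H]([S@@](=O)c2ccc(C)cc2)[C@H](CC(=O)O)O1 | intermediate
10 | 2-[(2S,3R,5S)-5-ethenyl-5-methyl-3-[(R)-4-methylbenzenesulfinyl]oxolan-2-yl]acetic acid | C=C[C@]1(C)C[C@@H]([S@@](=O)c2ccc(C)cc2)[C@H](CC(=O)O)O1 | intermediate
11 | S-pyridin-2-yl 2-[(2S,3R,5S)-5-ethenyl-5-methyl-3-[(R)-4-methylbenzenesulfinyl]oxolan-2-yl]ethanethioate | C=C[C@]1(C)C[C@@H]([S@@](=O)c2ccc(C)cc2)[C@H](CC(=O)Sc2ccccn2)O1 | intermediate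
12 | (R)-carvone | CC1=CC[C@H](CC1=O)C(C)=C | starting material
13 | (1R,4R,6R)-1-methyl-4-(prop-1-en-2-yl)-7-oxabicyclo[4.1.0]heptan-2-one | C=C(C)[C@@H]1C[C@H]2O[C@@]2(C)C(=O)C1 | intermediate
14 | (5R)-2,3-dihydroxy-2-methyl-5-(prop-1-en-2-yl)cyclohexan-1-one (diol; carbinol configurations not defined) | C=C(C)[C@@H]1CC(O)C(C)(O)C(=O)C1 | intermediate (not isolated)
15 | (3R)-5,6-dioxo-3-(prop-1-en-2-yl)heptanal | C=C(C)[C@H](CC=O)CC(=O)C(C)=O | intermediate (not isolated)
16 | (3R)-5-oxo-3-(prop-1-en-2-yl)pentanoic acid | C=C(C)[C@@H](CC(=O)O)CC=O | intermediate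
17 | methyl 2-[bis(2,2,2-trifluoroethoxy)phosphoryl]acetate | COC(=O)CP(=O)(OCC(F)(F)F)OCC(F)(F)F | starting material
18 | methyl 2-[bis(2,2,2-trifluoroethoxy)phosphoryl]pent-4-enoate (racemic) | COC(=O)C(CC=C)P(=O)(OCC(F)(F)F)OCC(F)(F)F | intermediate
19 | (3R,5Z)-6-(methoxycarbonyl)-3-(prop-1-en-2-yl)nona-5,8-dienoic acid | C=C(C)[C@@H](CC(=O)O)C/C=C(\C(=O)OC)CC=C | intermediate
20 | 1,3-dioxoisoindolin-2-yl (3R,5Z)-6-(methoxycarbonyl)-3-(prop-1-en-2-yl)nona-5,8-dienoate | C=C(C)[C@@H](CC(=O)ON1C(=O)c2ccccc2C1=O)C/C=C(\C(=O)OC)CC=C | intermediate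
21 | methyl (2Z,5R)-8-[(2S,3R,5S)-5-ethenyl-5-methyl-3-[(R)-4-methylbenzenesulfinyl]oxolan-2-yl]-7-oxo-2-(prop-2-en-1-yl)-5-(prop-1-en-2-yl)oct-2-enoate | C=C[C@]1(C)C[C@@H]([S@@](=O)c2ccc(C)cc2)[C@H](CC(=O)C[C@H](C(C)=C)C/C=C(\C(=O)OC)CC=C)O1 | intermediate
22 | methyl (1S,2E,5Z,8R,12S,13R)-1-methyl-13-[(R)-4-methylbenzenesulfinyl]-10-oxo-8-(prop-1-en-2-yl)-15-oxabicyclo[10.2.1]pentadeca-2,5-diene-5-carboxylate (2E drawn; the 2Z isomer serves equally) | C=C(C)[C@@H]1C/C=C(\C(=O)OC)C/C=C/[C@]2(C)C[C@@H]([S@@](=O)c3ccc(C)cc3)[C@H](CC(=O)C1)O2 | intermediate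
23 | methyl (1R,5Z,8R,12S,13R)-1-methyl-13-[(R)-4-methylbenzenesulfinyl]-3,10-dioxo-8-(prop-1-en-2-yl)-15-oxabicyclo[10.2.1]pentadec-5-ene-5-carboxylate | C=C(C)[C@@H]1C/C=C(\C(=O)OC)CC(=O)C[C@]2(C)C[C@@H]([S@@](=O)c3ccc(C)cc3)[C@H](CC(=O)C1)O2 | intermediate
24 | methyl (1R,5Z,8R,12S)-1-methyl-13-[(4-methylphenyl)sulfanyl]-3,10-dioxo-8-(prop-1-en-2-yl)-13-(trifluoroacetoxy)-15-oxabicyclo[10.2.1]pentadec-5-ene-5-carboxylate (C13 configuration not defined) | C=C(C)[C@@H]1C/C=C(\C(=O)OC)CC(=O)C[C@]2(C)CC(OC(=O)C(F)(F)F)(Sc3ccc(C)cc3)[C@H](CC(=O)C1)O2 | intermediate (not isolated)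
25 | methyl (1R,5Z,8R,12S)-1-methyl-3,10,13-trioxo-8-(prop-1-en-2-yl)-15-oxabicyclo[10.2.1]pentadec-5-ene-5-carboxylate | C=C(C)[C@@H]1C/C=C(\C(=O)OC)CC(=O)C[C@]2(C)CC(=O)[C@H](CC(=O)C1)O2 | target

Total step count: 16. Longest linear sequence: 10 steps (maltol 3 to 25 through steps 2–7 and 13–16).

Steps most likely to fail

Step 3. The ylide may dimerise faster than it adds to the only moderately activated vinyl sulfoxide, and sulfur may discriminate poorly between the two ylide faces, so that much material ends in the wrong diastereomeric series. Fallback: salt 4 is treated with the same base in the presence of the electron-rich 4-methylphenyl vinyl sulfide, which should add like an enol ether with the same regiochemistry, to give racemic (1S,5S,6R)-3-methoxy-1-methyl-6-[(4-methylphenyl)sulfanyl]-8-oxabicyclo[3.2.1]oct-3-en-2-one F1. Kagan–Modena oxidation (Ti(OiPr)4, diethyl tartrate of whichever enantiomeric series gives the (R)-sulfinyl group, cumene hydroperoxide, CH2Cl2, −20 °C) then sets the sulfur stereocentre under reagent control in both enantiomers of F1. This gives 6 and its diastereomer (1R,5R,6S)-3-methoxy-1-methyl-6-[(R)-4-methylbenzenesulfinyl]-8-oxabicyclo[3.2.1]oct-3-en-2-one F2, which are separated by chromatography. The route is rejoined at 6.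

Step 13. Reduction or homocoupling of the radical partner and zinc-induced loss of the thioester may outrun the cross-coupling. Fallback: acid 19 is converted (N-hydroxypyridine-2-thione, DIC) into the Barton ester 2-thioxopyridin-1(2H)-yl (3R,5Z)-6-(methoxycarbonyl)-3-(prop-1-en-2-yl)nona-5,8-dienoate F3. Photolysis of F3 with iodoform gives methyl (2Z,5S)-5-(iodomethyl)-6-methyl-2-(prop-2-en-1-yl)hepta-2,6-dienoate F4. Zinc insertion (Zn, LiCl, THF) gives the alkylzinc iodide [(2S,4Z)-5-(methoxycarbonyl)-2-(prop-1-en-2-yl)octa-4,7-dien-1-yl]zinc iodide F5, and Fukuyama coupling of F5 with thioester 11 (PdCl2(PPh3)2, THF/toluene, rt) returns to ketone 21.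

Step 15. On the macrocycle the acid may move the enoate double bond into conjugation with the new ketone or hydrate the isopropenyl group, and the ring conformation may erode the regioselectivity of water attack. Fallback: the oxidation is moved to an acyclic stage and the ring is closed by olefination instead.
- Vinyl acid 10 undergoes cross-metathesis with phosphonate 18 (second-generation Hoveyda–Grubbs catalyst) to give 2-[(2S,3R,5S)-5-[(1E)-4-[bis(2,2,2-trifluoroethoxy)phosphoryl]-5-methoxy-5-oxopent-1-en-1-yl]-5-methyl-3-[(R)-4-methylbenzenesulfinyl]oxolan-2-yl]acetic acid F6.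
- Wacker–Tsuji oxidation (same conditions as step 15, now without isopropenyl group or enoate) gives 2-[(2S,3R,5R)-5-[4-[bis(2,2,2-trifluoroethoxy)phosphoryl]-5-methoxy-2,5-dioxopentyl]-5-methyl-3-[(R)-4-methylbenzenesulfinyl]oxolan-2-yl]acetic acid F7.
- Thioester formation as in step 7 gives the S-pyridin-2-yl thioester of F7, F8.
- Acid–aldehyde 16 is converted as in step 12 into 1,3-dioxoisoindolin-2-yl (3R)-5-oxo-3-(prop-1-en-2-yl)pentanoate F9.
- Nickel-catalysed coupling of F8 with F9 as in step 13 gives methyl 2-[bis(2,2,2-trifluoroethoxy)phosphoryl]-5-[(2R,4R,5S)-5-[(4R)-2,6-dioxo-4-(prop-1-en-2-yl)hexyl]-2-methyl-4-[(R)-4-methylbenzenesulfinyl]oxolan-2-yl]-4-oxopentanoate F10.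
- Intramolecular Still–Gennari olefination of F10 (KHMDS, 18-crown-6, THF, high dilution, −78 °C) closes the ring and rejoins the route at 23.

Further compounds
F1 | step 3 | rac-(1S,5S,6R)-3-methoxy-1-methyl-6-[(4-methylphenyl)sulfanyl]-8-oxabicyclo[3.2.1]oct-3-en-2-one (one enantiomer drawn) | O=C1[C@]2(C)C[C@@H](Sc3ccc(C)cc3)[C@H](C=C1OC)O2
F2 | step 3 | (1R,5R,6S)-3-methoxy-1-methyl-6-[(R)-4-methylbenzenesulfinyl]-8-oxabicyclo[3.2.1]oct-3-en-2-one | O=C1[C@@]2(C)C[C@H]([S@@](=O)c3ccc(C)cc3)[C@@H](C=C1OC)O2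
F3 | step 13 | 2-thioxopyridin-1(2H)-yl (3R,5Z)-6-(methoxycarbonyl)-3-(prop-1-en-2-yl)nona-5,8-dienoate | C=C(C)[C@@H](CC(=O)On1ccccc1=S)C/C=C(\C(=O)OC)CC=C
F4 | step 13 | methyl (2Z,5S)-5-(iodomethyl)-6-methyl-2-(prop-2-en-1-yl)hepta-2,6-dienoate | C=C(C)[C@@H](CI)C/C=C(\C(=O)OC)CC=C
F5 | step 13 | [(2S,4Z)-5-(methoxycarbonyl)-2-(prop-1-en-2-yl)octa-4,7-dien-1-yl]zinc iodide | C=C(C)[C@@H](C[Zn]I)C/C=C(\C(=O)OC)CC=C
F6 | step 15 | 2-[(2S,3R,5S)-5-[(1E)-4-[bis(2,2,2-trifluoroethoxy)phosphoryl]-5-methoxy-5-oxopent-1-en-1-yl]-5-methyl-3-[(R)-4-methylbenzenesulfinyl]oxolan-2-yl]acetic acid | COC(=O)C(C/C=C/[C@]1(C)C[C@@H]([S@@](=O)c2ccc(C)cc2)[C@H](CC(=O)O)O1)P(=O)(OCC(F)(F)F)OCC(F)(F)F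
F7 | step 15 | 2-[(2S,3R,5R)-5-[4-[bis(2,2,2-trifluoroethoxy)phosphoryl]-5-methoxy-2,5-dioxopentyl]-5-methyl-3-[(R)-4-methylbenzenesulfinyl]oxolan-2-yl]acetic acid | COC(=O)C(CC(=O)C[C@]1(C)C[C@@H]([S@@](=O)c2ccc(C)cc2)[C@H](CC(=O)O)O1)P(=O)(OCC(F)(F)F)OCC(F)(F)F
F8 | step 15 | S-pyridin-2-yl 2-[(2S,3R,5R)-5-[4-[bis(2,2,2-trifluoroethoxy)phosphoryl]-5-methoxy-2,5-dioxopentyl]-5-methyl-3-[(R)-4-methylbenzenesulfinyl]oxolan-2-yl]ethanethioate | COC(=O)C(CC(=O)C[C@]1(C)C[C@@H]([S@@](=O)c2ccc(C)cc2)[C@H](CC(=O)Sc2ccccn2)O1)P(=O)(OCC(F)(F)F)OCC(F)(F)F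
F9 | step 15 | 1,3-dioxoisoindolin-2-yl (3R)-5-oxo-3-(prop-1-en-2-yl)pentanoate | C=C(C)[C@@H](CC(=O)ON1C(=O)c2ccccc2C1=O)CC=O
F10 | step 15 | methyl 2-[bis(2,2,2-trifluoroethoxy)phosphoryl]-5-[(2R,4R,5S)-5-[(4R)-2,6-dioxo-4-(prop-1-en-2-yl)hexyl]-2-methyl-4-[(R)-4-methylbenzenesulfinyl]oxolan-2-yl]-4-oxopentanoate | COC(=O)C(CC(=O)C[C@]1(C)C[C@@H]([S@@](=O)c2ccc(C)cc2)[C@H](CC(=O)C[C@H](C(C)=C)CC=O)O1)P(=O)(OCC(F)(F)F)OCC(F)(F)F
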